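The south-east run and the south-west run differ in both starting material and free catalyst, yet along their straight middle stretches target grows at 11.4 mM/min and 11.4 mM/min, practically the same slope. I call the first figure the ceiling rate, the straight-line growth of target that these two runs share, and I take it to be the pace at which solid reagent enters solution.

| setting | west | south-east | south-west | flask |
|---|---|---|---|---|
| starting material | 0.25 M | 1 M | 0.50 M | 0.50 M |
| solid reagent | 0.55 M | 0.55 M | 0.55 M | 0.550 M |
| free catalyst | 10 mM (in portions, 4) | 10 mM (in portions, 4) | 15 mM (in portions, 4) | 10 mM (in portions, 4) |
| remark | run made earlier; portions every 2.5 min | run made earlier; portions every 2.5 min | run made earlier; portions every 2.5 min | the portions of free catalyst follow each other after 2.5 min, the first at the start |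
| time |  |  |  | 1.0 h |

- west (time / min: target / %, starting material / %): 6.00: 5.1, 92.9; 12.0: 20.9, 76.8; 20.0: 43.2, 55.0; 25.0: 55.2, 43.9; 30.0: 65.0, 33.5; 40.0: 79.0, 18.6
- south-east (time / min: target / %, starting material / %): 2.50: 0.1, 99.4; 8.00: 3.9, 96.0; 12.0: 8.4, 90.8; 20.0: 17.4, 82.3; 30.0: 29.0, 70.4; 40.0: 40.3, 58.7
- south-west (time / min: target / %, starting material / %): 8.00: 8.2, 89.3; 15.0: 25.9, 71.8; 20.0: 37.7, 60.5; 30.0: 60.0, 38.1; 40.0: 77.9, 20.8

(readings scatter by 0.3 percentage points)

- given per volume of solution although it is solid: solid reagent
- the analysis behind the earlier runs scatters by 0.3 percentage points, standard deviation
- at the start none of the solid reagent is in solution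

- the target in the flask at 1.0 h, as a percentage of the starting material charged
- the starting material in the flask at 1.0 h, as a percentage of the starting material charged

This is my own reckoning of the curve for the flask. I expect it to start flat, as the west run does, which holds 5.1% target at 6.00 min. I then let it climb straight, and I allow it the ceiling rate at best. At that pace the solid reagent lasts 48.3 min. Its charge exceeds that of starting material, so the curve levels toward full conversion.

I put the knee near the west run's charge, since that run climbs at only 6.97 mM/min. From there I let the flask follow the west run, delayed by the extra starting material divided by the ceiling rate, 21.9 min. So 1.0 h in the flask is 38.1 min on the west run. The west tail falls by 0.0588 /min, which leaves 10.4% starting material. Carrying over the 2.40% that the west run misses at 40.0 min, I get target at 87.2%.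

The forecast says target 85% (80% to 90%) and starting material 13% (9% to 18%), since “it tracks the west curve shifted by about 25 min”. That delay of about 25 min stands against my 21.9 min, so the forecast keeps more starting material.

The flask gives target 85.4% and starting material 12.7%.

    starting material + free catalyst → catalyst intermediate A (k = 6.30 /M/min)
    partner + catalyst intermediate A → catalyst intermediate B (k = 17.0 /M/min)
    catalyst intermediate B → free catalyst + target (k = 230 /min)
    partner + target → over-reaction product (k = 0.00430 /M/min)
    solid reagent ⇌ partner, rate k5*(cs5 - [partner]) while solid is left; crystals form when [partner] > cs5 (solubility = 0.370 M, k = 0.0440 /min)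
    partner + catalyst intermediate B → spent catalyst (k = 0.0490 /M/min)

At 0.500 h the flask holds 50.2% starting material, which equals the west run's charge. At the ceiling rate that fall takes 21.9 min, but the flask took 30 min, flat start included, an average of 8.30 mM/min, slower than the ceiling rate.

In the neighbour charged with 0.33 M of solid reagent, the ceiling rate brings that charge in after about 28.9 min, sooner than the 43.9 min the starting material needs. Solid reagent is thus the limiting reagent there, and target should level near 66.0%. That neighbour gives target 64.7% and starting material 32.9%, with solid reagent at 0% and partner at 0.00165 M.

The runs stem from a simulated flask on assumed constants; noise was put on by code.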